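Ring B is disconnected at C5–C6 (labdane numbering). C5 lies between the quaternary carbons C4 and C10 and is β to the C19 carboxyl, so it is carried as the trigonal carbon of a ring-A β-keto ester enol triflate. A one-pot hydroboration/intramolecular B-alkyl Suzuki–Miyaura coupling joins C6, the terminus of a vinyl group on C8, to C5 and closes ring B as the tetrasubstituted C4=C5 enoate; both C8 epimers converge. Birch-type reductive methylation of that enoate then sets the trans ring fusion and C4. The precursor is a monocyclic triflate whose C10 and C9 come from an auxiliary-controlled Michael addition and a chirality-transferring Ireland–Claisen rearrangement.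

Key step: step 8

Remark: atoms are named by labdane numbering throughout (ring A = C1–C5, C10; ring B = C5–C10; C17 on C8; C18 and C19 on C4; C20 on C10); but-3-yn-2-one and 3-bromofuran-2(5H)-one are taken as purchasable.

Step 1
Reactants: 1 2-methylcyclohexan-1-one, 2 (S)-1-phenylethylamine, 3 but-3-yn-2-one
Product: 6 (R)-2-methyl-2-[(E)-3-oxobut-1-en-1-yl]cyclohexan-1-one, via imine 4 (not isolated), via Michael adduct imine 5 (not isolated)
Conditions: (i) 2, p-TsOH (cat.), toluene, reflux, azeotropic removal of water; (ii) 3, THF, 0 °C to rt; (iii) 20% aq. AcOH, rt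
Reagents that add atoms: water, O
Why: Deracemizing aza-ene-type Michael addition of the more substituted secondary enamine tautomer of 4 to the ynone, in which the phenyl group of the auxiliary shields one face so that the quaternary C10 should form in the (R) configuration, the concerted N–H transfer gives the (E)-enone, and mild acid hydrolysis frees the ketone.

Step 2
Reactants: 6 (R)-2-methyl-2-[(E)-3-oxobut-1-en-1-yl]cyclohexan-1-one
Product: 7 (R)-2-[(1E,3R)-3-hydroxybut-1-en-1-yl]-2-methylcyclohexan-1-one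
Conditions: (S)-2-methyl-CBS-oxazaborolidine (20 mol %), catecholborane, toluene, −78 °C; then MeOH, aq. NaHCO3
Reagents that add atoms: none
Why: Corey–Bakshi–Shibata reduction, in which the oxazaborolidine binds the unhindered enone carbonyl with the alkenyl group as the large substituent and should deliver hydride to give the (R)-carbinol at C12 under catalyst control, while the α-quaternary ring ketone is too hindered to compete and catecholborane spares the alkene.

Step 3
Reactants: 7 (R)-2-[(1E,3R)-3-hydroxybut-1-en-1-yl]-2-methylcyclohexan-1-one, 8 but-3-enoic acid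
Product: 9 (2R,3E)-4-[(1R)-1-methyl-2-oxocyclohexyl]but-3-en-2-yl but-3-enoate
Conditions: DCC, DMAP (5 mol %), CH2Cl2, −10 °C to 0 °C
Reagents that add atoms: none
Why: Steglich esterification of the secondary allylic alcohol with retention at C12, run cold with little DMAP so that the β,γ-unsaturated acyl group does not slip into conjugation.

Step 4
Reactants: 9 (2R,3E)-4-[(1R)-1-methyl-2-oxocyclohexyl]but-3-en-2-yl but-3-enoate
Product: 11 (3S,4E)-2-ethenyl-3-[(1R)-1-methyl-2-oxocyclohexyl]hex-4-enoic acid (C2 epimers), via bis-silyl ketene acetal 10 (not isolated)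
Conditions: LDA (2.5 equiv), Me3SiCl/Et3N (premixed), THF, −78 °C, then 65 °C; 1 M HCl
Reagents that add atoms: none
Why: Ireland–Claisen rearrangement of the silyl dienol ether through a chair transition state with the C13 methyl equatorial, so that the C8–C9 bond forms on the alkene face from which the C12–O bond leaves and the (R)-carbinol is transferred into the (S) configuration at C9 with an (E)-C11=C12 alkene, while C8 forms as a mixture that is corrected in step 10 and the ring ketone is masked in situ as its silyl enol ether.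

Step 5
Reactants: 11 (3S,4E)-2-ethenyl-3-[(1R)-1-methyl-2-oxocyclohexyl]hex-4-enoic acid (C2 epimers)
Product: 12 tert-butyl (3S,4E)-2-ethenyl-3-[(1R)-1-methyl-2-oxocyclohexyl]hex-4-enoate (C2 epimers)
Conditions: tert-butyl 2,2,2-trichloroacetimidate, BF3·OEt2 (cat.), cyclohexane/CH2Cl2, rt
Reagents that add atoms: tert-butyl 2,2,2-trichloroacetimidate, CC(C)(C)OC(=N)C(Cl)(Cl)Cl
Why: Acid-catalysed O-alkylation of the carboxylic acid by the trichloroacetimidate, which needs no base and so leaves the β,γ-unsaturated ester, the ketone and all stereocenters untouched.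

Step 6
Reactants: 12 tert-butyl (3S,4E)-2-ethenyl-3-[(1R)-1-methyl-2-oxocyclohexyl]hex-4-enoate (C2 epimers)
Product: 13 tert-butyl (3R)-3-[(3S,4E)-1-(tert-butoxy)-2-ethenyl-1-oxohex-4-en-3-yl]-3-methyl-2-oxocyclohexane-1-carboxylate (epimers at C1 and at the side-chain C2)
Conditions: LDA (1.1 equiv), THF, −78 °C; Boc2O, −78 °C to −20 °C; aq. NH4Cl
Reagents that add atoms: di-tert-butyl dicarbonate (Boc2O), CC(C)(C)OC(=O)OC(=O)OC(C)(C)C
Why: Claisen-type C-acylation of the kinetic lithium enolate with a dicarbonate, regiodefined because C10 is quaternary and only C4 can enolize, and chemoselective because the unhindered ketone α-CH2 is deprotonated faster than the hindered tertiary C8–H; the new C4 centre becomes trigonal in step 7.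

Step 7
Reactants: 13 tert-butyl (3R)-3-[(3S,4E)-1-(tert-butoxy)-2-ethenyl-1-oxohex-4-en-3-yl]-3-methyl-2-oxocyclohexane-1-carboxylate
Product: 14 tert-butyl (3R)-3-[(3S,4E)-1-(tert-butoxy)-2-ethenyl-1-oxohex-4-en-3-yl]-3-methyl-2-{[(trifluoromethyl)sulfonyl]oxy}cyclohex-1-ene-1-carboxylate (side-chain C2 epimers)
Conditions: i-Pr2NEt, Tf2O, CH2Cl2, −78 °C to 0 °C
Reagents that add atoms: trifluoromethanesulfonic anhydride (Tf2O), O=S(=O)(OS(=O)(=O)C(F)(F)F)C(F)(F)F
Why: O-Triflation of the β-keto ester enol (enol triflate formation) fixes C5 as a trigonal, electrophilic carbon conjugated with the C19 ester, and the amine base is too weak to touch C8–H.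

Step 8
Reactants: 14 tert-butyl (3R)-3-[(3S,4E)-1-(tert-butoxy)-2-ethenyl-1-oxohex-4-en-3-yl]-3-methyl-2-{[(trifluoromethyl)sulfonyl]oxy}cyclohex-1-ene-1-carboxylate
Product: 16 di-tert-butyl (4aR,5S)-4a-methyl-5-[(E)-prop-1-en-1-yl]-2,3,4,4a,5,6,7,8-octahydronaphthalene-1,6-dicarboxylate (C6 epimers), via B-alkyl-9-BBN 15 (not isolated)
Conditions: 9-BBN (1.1 equiv), THF, 0 °C to rt; then PdCl2(dppf) (10 mol %), AsPh3, Cs2CO3, DMF/THF/H2O, 50 °C, high dilution
Reagents that add atoms: none
Why: 9-BBN should hydroborate only the terminal vinyl group on C8 (boron on C6), because the (E)-propenyl group is 1,2-disubstituted and the enol triflate is tetrasubstituted and electron-poor; zerovalent palladium then inserts into the C5–OTf bond, base-assisted transmetalation transfers the primary B-alkyl group, and reductive elimination forms the C5–C6 bond. The closest known reaction type is the intramolecular B-alkyl Suzuki–Miyaura coupling of alkenyl triflates, including enol triflates of β-keto esters. Ring B closes as a six-membered carbocycle by reductive elimination from a seven-membered alkyl(alkenyl) palladacycle of divalent palladium, exo to the ring-A double bond, which stays at C4=C5. No stereocenter is created: C5 is kept trigonal on purpose so that C5 and C4 are set afterwards on the rigid bicycle, and both C8 epimers of 14 react alike. The step needs chemoselective hydroboration (secured by the substitution pattern of the three alkenes), cyclization over oligomerization (high dilution) and reductive elimination faster than β-hydride elimination (wide-bite-angle dppf, AsPh3, primary alkyl group).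

Step 9
Reactants: 16 di-tert-butyl (4aR,5S)-4a-methyl-5-[(E)-prop-1-en-1-yl]-2,3,4,4a,5,6,7,8-octahydronaphthalene-1,6-dicarboxylate (C6 epimers)
Product: 18 di-tert-butyl (1S,4aR,5S,8aR)-1,4a-dimethyl-5-[(E)-prop-1-en-1-yl]decahydronaphthalene-1,6-dicarboxylate (C6 epimers), via lithium ester enolate 17 (not isolated)
Conditions: Li, NH3(l)/THF, t-BuOH (1 equiv), −78 °C; then MeI (excess), −78 °C to −33 °C
Reagents that add atoms: iodomethane (MeI), CI
Why: Birch-type reductive alkylation of the α,β-unsaturated ester, in which the C5 carbanion is protonated axially on the α face (trans to the C10 methyl) to give the trans-decalin and the ester enolate 17 is methylated from the equatorial α face, away from the 1,3-diaxial C10 methyl, so that the C19 ester ends up axial (β) and the C18 methyl equatorial (α).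

Step 10
Reactants: 18 di-tert-butyl (1S,4aR,5S,8aR)-1,4a-dimethyl-5-[(E)-prop-1-en-1-yl]decahydronaphthalene-1,6-dicarboxylate (C6 epimers)
Product: 19 di-tert-butyl (1S,4aR,5S,6R,8aR)-1,4a-dimethyl-5-[(E)-prop-1-en-1-yl]decahydronaphthalene-1,6-dicarboxylate
Conditions: KOt-Bu (0.5 equiv), t-BuOH/THF, 50 °C
Reagents that add atoms: none
Why: Thermodynamic epimerization through the C8 ester enolate (the C4 ester cannot enolize) should funnel both C8 epimers into the 8α equatorial ester, trans-diequatorial to the C9 side chain and free of the 1,3-diaxial clash with the C10 methyl.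

Step 11
Reactants: 19 di-tert-butyl (1S,4aR,5S,6R,8aR)-1,4a-dimethyl-5-[(E)-prop-1-en-1-yl]decahydronaphthalene-1,6-dicarboxylate
Product: 20 di-tert-butyl (1S,4aR,5S,6R,8aR)-5-ethenyl-1,4a-dimethyldecahydronaphthalene-1,6-dicarboxylate
Conditions: ethylene (1 atm), second-generation Grubbs catalyst (5 mol %), CH2Cl2, 40 °C
Reagents that add atoms: ethylene, C=C
Why: Ethenolysis (cross-metathesis with ethylene) exchanges the propenyl terminus for a methylene, driven by loss of volatile propene, and touches no stereocenter.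

Step 12
Reactants: 20 di-tert-butyl (1S,4aR,5S,6R,8aR)-5-ethenyl-1,4a-dimethyldecahydronaphthalene-1,6-dicarboxylate, 21 3-bromofuran-2(5H)-one
Product: 23 di-tert-butyl (1S,4aR,5S,6R,8aR)-1,4a-dimethyl-5-[2-(2-oxo-2,5-dihydrofuran-3-yl)ethyl]decahydronaphthalene-1,6-dicarboxylate, via B-alkyl-9-BBN 22 (not isolated)
Conditions: 9-BBN, THF, rt to 50 °C; then 21, PdCl2(dppf) (10 mol %), AsPh3, K3PO4 (aq.), DMF, rt
Reagents that add atoms: none
Why: One-pot hydroboration/B-alkyl Suzuki–Miyaura coupling, in which 9-BBN adds to the terminal carbon C12 and the B-alkyl group couples with the α-bromo enoate of 21 under mild phosphate base, forming C12–C13 with the butenolide already at its final oxidation level and no new stereocenter.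

Step 13
Reactants: 23 di-tert-butyl (1S,4aR,5S,6R,8aR)-1,4a-dimethyl-5-[2-(2-oxo-2,5-dihydrofuran-3-yl)ethyl]decahydronaphthalene-1,6-dicarboxylate
Product: 24 (1S,4aR,5S,6R,8aR)-1,4a-dimethyl-5-[2-(2-oxo-2,5-dihydrofuran-3-yl)ethyl]decahydronaphthalene-1,6-dicarboxylic acid (CNP0478950.1)
Conditions: CF3CO2H/CH2Cl2 (1:3), rt
Reagents that add atoms: none
Why: Acidolysis of both tert-butyl esters (E1 loss of 2-methylpropene) frees the two carboxylic acids without base, so the butenolide and the C8 configuration should be preserved.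

Compound list
1 | 2-methylcyclohexan-1-one (racemic) | CC1CCCCC1=O | starting material
2 | (S)-1-phenylethylamine | C[C@H](N)c1ccccc1 | starting material
3 | but-3-yn-2-one | CC(=O)C#C | starting material
4 | (S)-N-(2-methylcyclohexylidene)-1-phenylethanamine | CC1CCCCC1=N[C@@H](C)c1ccccc1 | intermediate
5 | (S)-N-{(2R)-2-methyl-2-[(E)-3-oxobut-1-en-1-yl]cyclohexylidene}-1-phenylethanamine | C[C@]1(/C=C/C(C)=O)CCCCC1=N[C@@H](C)c1ccccc1 | intermediate
6 | (R)-2-methyl-2-[(E)-3-oxobut-1-en-1-yl]cyclohexan-1-one | C[C@]1(/C=C/C(C)=O)CCCCC1=O | intermediate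
7 | (R)-2-[(1E,3R)-3-hydroxybut-1-en-1-yl]-2-methylcyclohexan-1-one | C[C@]1(/C=C/[C@@H](C)O)CCCCC1=O | intermediate
8 | but-3-enoic acid | OC(=O)CC=C | starting material
9 | (2R,3E)-4-[(1R)-1-methyl-2-oxocyclohexyl]but-3-en-2-yl but-3-enoate | C[C@]1(/C=C/[C@@H](C)OC(=O)CC=C)CCCCC1=O | intermediate
10 | trimethylsilyl ketene acetal of 9 with the ring ketone as its trimethylsilyl enol ether | C[C@]1(/C=C/[C@@H](C)OC(O[Si](C)(C)C)=CC=C)CCCC=C1O[Si](C)(C)C | intermediate
11 | (3S,4E)-2-ethenyl-3-[(1R)-1-methyl-2-oxocyclohexyl]hex-4-enoic acid (C2 epimers) | C[C@]1([C@@H](/C=C/C)C(C=C)C(=O)O)CCCCC1=O | intermediate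
12 | tert-butyl (3S,4E)-2-ethenyl-3-[(1R)-1-methyl-2-oxocyclohexyl]hex-4-enoate (C2 epimers) | C[C@]1([C@@H](/C=C/C)C(C=C)C(=O)OC(C)(C)C)CCCCC1=O | intermediate
13 | tert-butyl (3R)-3-[(3S,4E)-1-(tert-butoxy)-2-ethenyl-1-oxohex-4-en-3-yl]-3-methyl-2-oxocyclohexane-1-carboxylate | C[C@]1([C@@H](/C=C/C)C(C=C)C(=O)OC(C)(C)C)CCCC(C(=O)OC(C)(C)C)C1=O | intermediate
14 | tert-butyl (3R)-3-[(3S,4E)-1-(tert-butoxy)-2-ethenyl-1-oxohex-4-en-3-yl]-3-methyl-2-{[(trifluoromethyl)sulfonyl]oxy}cyclohex-1-ene-1-carboxylate | C[C@]1([C@@H](/C=C/C)C(C=C)C(=O)OC(C)(C)C)CCCC(C(=O)OC(C)(C)C)=C1OS(=O)(=O)C(F)(F)F | intermediate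
15 | B-alkyl-9-borabicyclo[3.3.1]nonane from hydroboration of the C8 vinyl group of 14 (boron on C6) | C[C@]1([C@@H](/C=C/C)C(CCB2C3CCCC2CCC3)C(=O)OC(C)(C)C)CCCC(C(=O)OC(C)(C)C)=C1OS(=O)(=O)C(F)(F)F | intermediate
16 | di-tert-butyl (4aR,5S)-4a-methyl-5-[(E)-prop-1-en-1-yl]-2,3,4,4a,5,6,7,8-octahydronaphthalene-1,6-dicarboxylate (C6 epimers; 10β-methyl, 9β-propenyl) | C[C@]12CCCC(C(=O)OC(C)(C)C)=C1CCC(C(=O)OC(C)(C)C)[C@@H]2/C=C/C | intermediate
17 | lithium enolate of the C19 tert-butyl ester after reduction (5α-H, trans-fused) | C[C@]12CCCC(=C(O[Li])OC(C)(C)C)[C@@H]1CCC(C(=O)OC(C)(C)C)[C@@H]2/C=C/C | intermediate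
18 | di-tert-butyl (1S,4aR,5S,8aR)-1,4a-dimethyl-5-[(E)-prop-1-en-1-yl]decahydronaphthalene-1,6-dicarboxylate (C6 epimers) | C[C@]12CCC[C@](C)(C(=O)OC(C)(C)C)[C@@H]1CCC(C(=O)OC(C)(C)C)[C@@H]2/C=C/C | intermediate
19 | di-tert-butyl (1S,4aR,5S,6R,8aR)-1,4a-dimethyl-5-[(E)-prop-1-en-1-yl]decahydronaphthalene-1,6-dicarboxylate | C[C@]12CCC[C@](C)(C(=O)OC(C)(C)C)[C@@H]1CC[C@@H](C(=O)OC(C)(C)C)[C@@H]2/C=C/C | intermediate
20 | di-tert-butyl (1S,4aR,5S,6R,8aR)-5-ethenyl-1,4a-dimethyldecahydronaphthalene-1,6-dicarboxylate | C[C@]12CCC[C@](C)(C(=O)OC(C)(C)C)[C@@H]1CC[C@@H](C(=O)OC(C)(C)C)[C@@H]2C=C | intermediate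
21 | 3-bromofuran-2(5H)-one | BrC1=CCOC1=O | starting material
22 | B-alkyl-9-borabicyclo[3.3.1]nonane from hydroboration of the C9 vinyl group of 20 (boron on C12) | C[C@]12CCC[C@](C)(C(=O)OC(C)(C)C)[C@@H]1CC[C@@H](C(=O)OC(C)(C)C)[C@@H]2CCB1C2CCCC1CCC2 | intermediate
23 | di-tert-butyl (1S,4aR,5S,6R,8aR)-1,4a-dimethyl-5-[2-(2-oxo-2,5-dihydrofuran-3-yl)ethyl]decahydronaphthalene-1,6-dicarboxylate | C[C@]12CCC[C@](C)(C(=O)OC(C)(C)C)[C@@H]1CC[C@@H](C(=O)OC(C)(C)C)[C@@H]2CCC1=CCOC1=O | intermediate
24 | (1S,4aR,5S,6R,8aR)-1,4a-dimethyl-5-[2-(2-oxo-2,5-dihydrofuran-3-yl)ethyl]decahydronaphthalene-1,6-dicarboxylic acid | C[C@]12CCC[C@](C)(C(=O)O)[C@@H]1CC[C@@H](C(=O)O)[C@@H]2CCC1=CCOC1=O | target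

Total step count: 13. Longest linear sequence: 13 steps, from 1.

Steps most likely to fail

Step 8 (key step). Oxidative addition and transmetalation at the hindered, tetrasubstituted triflate next to the quaternary C10 may be slow, so that protodeboronation, β-hydride elimination or intermolecular coupling overtakes ring closure. The fallback sets out from 14 and closes the same bond through a nickel-mediated radical manifold. Borane 15, made as before, would be iodinolysed (I2, NaOMe, THF) to the primary iodide tert-butyl (3R)-3-[(3S,4E)-1-(tert-butoxy)-2-(2-iodoethyl)-1-oxohex-4-en-3-yl]-3-methyl-2-{[(trifluoromethyl)sulfonyl]oxy}cyclohex-1-ene-1-carboxylate F1. Intramolecular reductive cross-electrophile coupling of the alkenyl triflate with the alkyl iodide (NiCl2·glyme, 4,4′-di-tert-butyl-2,2′-bipyridine, Mn powder, DMA, high dilution) would then give 16, where the route is rejoined.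

Step 1. The reactive ynone may polymerize or add twice, and regio- or facial control in the aza-ene addition may erode, so that C10 is not formed cleanly in one configuration. The fallback sets out from 1 and builds C10 by decarboxylative asymmetric allylic alkylation instead. Thermodynamic silylation (Me3SiCl, NaI, Et3N, MeCN) would give 2-methyl-1-(trimethylsilyloxy)cyclohex-1-ene F2. MeLi followed by allyl chloroformate would give allyl 2-methylcyclohex-1-en-1-yl carbonate F3. Pd2(dba)3 with the (R)-configured tert-butyl-PHOX ligand, chosen to deliver the (R)-ketone, would give (R)-2-allyl-2-methylcyclohexan-1-one F4. Alkene isomerization with RuHCl(CO)(PPh3)3 would give (R)-2-methyl-2-[(E)-prop-1-en-1-yl]cyclohexan-1-one F5. Cross-metathesis of F5 with methyl vinyl ketone (second-generation Hoveyda–Grubbs catalyst, CH2Cl2, 40 °C) would rejoin the route at 6.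

Step 12. Hydroboration of the hindered vinyl group may be slow, and the base-sensitive bromobutenolide may be debrominated or degraded before cross-coupling occurs. The fallback sets out from 20 and builds the butenolide by enolate alkylation and sulfoxide elimination. Hydroboration–oxidation (9-BBN; NaBO3) would give di-tert-butyl (1S,4aR,5S,6R,8aR)-5-(2-hydroxyethyl)-1,4a-dimethyldecahydronaphthalene-1,6-dicarboxylate F6. Appel iodination (PPh3, I2, imidazole) would give di-tert-butyl (1S,4aR,5S,6R,8aR)-5-(2-iodoethyl)-1,4a-dimethyldecahydronaphthalene-1,6-dicarboxylate F7. Alkylation of the lithium enolate of 3-(phenylsulfanyl)oxolan-2-one with F7 (LDA, THF/DMPU) would give di-tert-butyl (1S,4aR,5S,6R,8aR)-1,4a-dimethyl-5-{2-[2-oxo-3-(phenylsulfanyl)oxolan-3-yl]ethyl}decahydronaphthalene-1,6-dicarboxylate F8. Oxidation (mCPBA, −78 °C) would give di-tert-butyl (1S,4aR,5S,6R,8aR)-5-{2-[3-(benzenesulfinyl)-2-oxooxolan-3-yl]ethyl}-1,4a-dimethyldecahydronaphthalene-1,6-dicarboxylate F9. Thermal syn-elimination of F9 (toluene, 110 °C), expected to favour the endocyclic alkene, would rejoin the route at 23.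

Further compounds
F1 | step 8 | tert-butyl (3R)-3-[(3S,4E)-1-(tert-butoxy)-2-(2-iodoethyl)-1-oxohex-4-en-3-yl]-3-methyl-2-{[(trifluoromethyl)sulfonyl]oxy}cyclohex-1-ene-1-carboxylate | C[C@]1([C@@H](/C=C/C)C(CCI)C(=O)OC(C)(C)C)CCCC(C(=O)OC(C)(C)C)=C1OS(=O)(=O)C(F)(F)F
F2 | step 1 | 2-methyl-1-(trimethylsilyloxy)cyclohex-1-ene | CC1=C(O[Si](C)(C)C)CCCC1
F3 | step 1 | allyl 2-methylcyclohex-1-en-1-yl carbonate | CC1=C(OC(=O)OCC=C)CCCC1
F4 | step 1 | (R)-2-allyl-2-methylcyclohexan-1-one | C[C@]1(CC=C)CCCCC1=O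
F5 | step 1 | (R)-2-methyl-2-[(E)-prop-1-en-1-yl]cyclohexan-1-one | C[C@]1(/C=C/C)CCCCC1=O
F6 | step 12 | di-tert-butyl (1S,4aR,5S,6R,8aR)-5-(2-hydroxyethyl)-1,4a-dimethyldecahydronaphthalene-1,6-dicarboxylate | C[C@]12CCC[C@](C)(C(=O)OC(C)(C)C)[C@@H]1CC[C@@H](C(=O)OC(C)(C)C)[C@@H]2CCO
F7 | step 12 | di-tert-butyl (1S,4aR,5S,6R,8aR)-5-(2-iodoethyl)-1,4a-dimethyldecahydronaphthalene-1,6-dicarboxylate | C[C@]12CCC[C@](C)(C(=O)OC(C)(C)C)[C@@H]1CC[C@@H](C(=O)OC(C)(C)C)[C@@H]2CCI
F8 | step 12 | di-tert-butyl (1S,4aR,5S,6R,8aR)-1,4a-dimethyl-5-{2-[2-oxo-3-(phenylsulfanyl)oxolan-3-yl]ethyl}decahydronaphthalene-1,6-dicarboxylate | C[C@]12CCC[C@](C)(C(=O)OC(C)(C)C)[C@@H]1CC[C@@H](C(=O)OC(C)(C)C)[C@@H]2CCC1(Sc2ccccc2)CCOC1=O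
F9 | step 12 | di-tert-butyl (1S,4aR,5S,6R,8aR)-5-{2-[3-(benzenesulfinyl)-2-oxooxolan-3-yl]ethyl}-1,4a-dimethyldecahydronaphthalene-1,6-dicarboxylate | C[C@]12CCC[C@](C)(C(=O)OC(C)(C)C)[C@@H]1CC[C@@H](C(=O)OC(C)(C)C)[C@@H]2CCC1(S(=O)c2ccccc2)CCOC1=O
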